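**Plan**

- Retrosynthesis first removes three benzyl ethers, then cuts C8–C8a and C4a–C5 of ring A of flavone 1. That ring carries a free C5 hydroxyl and a C7 methyl ether, a 1-hydroxy-3-methoxy pattern on the C4a–C8a edge that a 1,3-dimethoxy-1-silyloxybutadiene can deliver onto a sulfinyl-activated pyranone.
- The pyranone (ring C of flavone 1) is cut at C2–C3 (acylation of an enaminone anion) and O1–C8a (addition–elimination), giving a ring B aroyl chloride and a sulfinyl enaminone.
- The biaryl bond C8 (flavone 2)–C3' (flavone 1) is cut by a Suzuki–Miyaura coupling, and flavone 2 is cut to a chalcone.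
- Forward order: rings of flavone 2 (chalcone, oxidative closure of ring C), C8 iodination, biaryl bond, pyranone ring, ring A of flavone 1 last, global debenzylation.
- The target has no stereocentre. The ring-fusion centres formed in the cycloaddition and the sulfur centre are erased in the same step.

Key step: step 14

Assumption: the sulfoxide is used as the racemate and drawn without a descriptor, since sulfur leaves in step 14; the biaryl axis between the two flavone units is treated as configurationally undefined, as in the target.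

**Route**

Step 1
Reactants: 1 2',4',6'-trihydroxyacetophenone
Product: 2 1-[2,4-bis(benzyloxy)-6-hydroxyphenyl]ethanone
Conditions: BnBr (2.1 equiv), K2CO3, DMF, rt
Reagents that add atoms: benzyl bromide, BrCc1ccccc1
Why: Williamson etherification should alkylate two phenols, while the last ortho hydroxyl, hydrogen-bonded to the acetyl carbonyl, is much less nucleophilic and stays free.

Step 2
Reactants: 2 1-[2,4-bis(benzyloxy)-6-hydroxyphenyl]ethanone; 3 4-methoxybenzaldehyde
Product: 4 (E)-1-[2,4-bis(benzyloxy)-6-hydroxyphenyl]-3-(4-methoxyphenyl)prop-2-en-1-one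
Conditions: KOH, EtOH, rt; then aq HCl
Reagents that add atoms: none
Why: Claisen–Schmidt condensation of the acetophenone enolate with a non-enolisable aldehyde, followed by dehydration, should give the conjugated E-chalcone.

Step 3
Reactants: 4 (E)-1-[2,4-bis(benzyloxy)-6-hydroxyphenyl]-3-(4-methoxyphenyl)prop-2-en-1-one
Product: 5 5,7-bis(benzyloxy)-2-(4-methoxyphenyl)-4H-chromen-4-one
Conditions: I2 (cat.), DMSO, 130 °C
Reagents that add atoms: none
Why: Iodine-mediated oxidative cyclisation of a 2'-hydroxychalcone (oxa-Michael closure, α-iodination, loss of HI, DMSO as terminal oxidant) is the standard flavone synthesis and tolerates aryl benzyl ethers.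

Step 4
Reactants: 5 5,7-bis(benzyloxy)-2-(4-methoxyphenyl)-4H-chromen-4-one
Product: 6 5,7-bis(benzyloxy)-8-iodo-2-(4-methoxyphenyl)-4H-chromen-4-one
Conditions: NIS, CF3CO2H (cat.), MeCN/CH2Cl2, 0 °C to rt
Reagents that add atoms: N-iodosuccinimide, O=C1CCC(=O)N1I
Why: Electrophilic aromatic iodination of a 5,7-dialkoxyflavone without a free C5 hydroxyl should occur at C8 (para to the C5 ether, ortho to the C7 ether), the usual halogenation site for this class, and ring A is far more electron-rich than the anisyl ring or C3.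

Step 5
Reactants: 7 methyl 4-hydroxy-3-iodobenzoate
Product: 8 methyl 4-(benzyloxy)-3-iodobenzoate
Conditions: BnBr, K2CO3, DMF, 50 °C
Reagents that add atoms: benzyl bromide, BrCc1ccccc1
Why: Williamson etherification of a phenol that is acidified by the para ester and ortho iodine should be clean.

Step 6
Reactants: 8 methyl 4-(benzyloxy)-3-iodobenzoate
Product: 9 methyl 4-(benzyloxy)-3-(4,4,5,5-tetramethyl-1,3,2-dioxaborolan-2-yl)benzoate
Conditions: B2pin2, PdCl2(dppf) (cat.), KOAc, 1,4-dioxane, 90 °C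
Reagents that add atoms: bis(pinacolato)diboron, CC1(C)OB(OC1(C)C)B1OC(C)(C)C(C)(C)O1
Why: Miyaura borylation (oxidative addition of the aryl iodide to zerovalent palladium, acetate-assisted transmetalation, reductive elimination) leaves the ester and benzyl ether untouched.

Step 7
Reactants: 6 5,7-bis(benzyloxy)-8-iodo-2-(4-methoxyphenyl)-4H-chromen-4-one; 9 methyl 4-(benzyloxy)-3-(4,4,5,5-tetramethyl-1,3,2-dioxaborolan-2-yl)benzoate
Product: 10 methyl 4-(benzyloxy)-3-[5,7-bis(benzyloxy)-2-(4-methoxyphenyl)-4-oxo-4H-chromen-8-yl]benzoate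
Conditions: Pd(OAc)2 (cat.), SPhos, K3PO4, toluene/H2O, 95 °C
Reagents that add atoms: none
Why: Suzuki–Miyaura coupling with a bulky, electron-rich biarylphosphine is the established way to tri-ortho-substituted biaryls of the 8-aryl-flavone type, and any ester hydrolysed by the base is converged in step 8.

Step 8
Reactants: 10 methyl 4-(benzyloxy)-3-[5,7-bis(benzyloxy)-2-(4-methoxyphenyl)-4-oxo-4H-chromen-8-yl]benzoate
Product: 11 4-(benzyloxy)-3-[5,7-bis(benzyloxy)-2-(4-methoxyphenyl)-4-oxo-4H-chromen-8-yl]benzoic acid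
Conditions: LiOH·H2O, THF/MeOH/H2O, 40 °C; then aq HCl
Reagents that add atoms: lithium hydroxide, [Li+].[OH-]
Why: Saponification of a methyl benzoate proceeds under conditions mild enough for the flavone, and any ring-opened diketone would reclose on acidification.

Step 9
Reactants: 11 4-(benzyloxy)-3-[5,7-bis(benzyloxy)-2-(4-methoxyphenyl)-4-oxo-4H-chromen-8-yl]benzoic acid
Product: 12 4-(benzyloxy)-3-[5,7-bis(benzyloxy)-2-(4-methoxyphenyl)-4-oxo-4H-chromen-8-yl]benzoyl chloride
Conditions: 1-chloro-N,N,2-trimethylprop-1-en-1-amine, CH2Cl2, 0 °C to rt; concentrate, use crude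
Reagents that add atoms: 1-chloro-N,N,2-trimethylprop-1-en-1-amine, CC(C)=C(Cl)N(C)C
Why: The α-chloroenamine converts the acid to its chloride under neutral conditions via an acyloxyiminium chloride, which avoids the HCl and the chloropyrylium formation that oxalyl or thionyl chloride could cause at the flavone carbonyl.

Step 10
Reactants: 13 methyl p-tolyl sulfoxide (racemic)
Product: 14 1-(p-tolylsulfinyl)propan-2-one
Conditions: LiN(iPr)2 (2.1 equiv), THF, −78 °C; EtOAc; then cold aq HCl
Reagents that add atoms: ethyl acetate, CCOC(C)=O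
Why: Claisen-type acylation of the α-sulfinyl carbanion by an ester gives the β-keto sulfoxide, and the second equivalent of base is taken up by the more acidic product, which prevents double acylation.

Step 11
Reactants: 14 1-(p-tolylsulfinyl)propan-2-one
Product: 15 (Z)-4-(dimethylamino)-3-(p-tolylsulfinyl)but-3-en-2-one (geometry as drawn, immaterial)
Conditions: Me2NCH(OMe)2, toluene, rt to 50 °C
Reagents that add atoms: N,N-dimethylformamide dimethyl acetal, COC(OC)N(C)C
Why: Aminomethylenation by the amide acetal occurs at the methylene activated by both C=O and S=O, with loss of two methanol, and the far less acidic acetyl methyl is not attacked under these mild conditions.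

Step 12
Reactants: 12 4-(benzyloxy)-3-[5,7-bis(benzyloxy)-2-(4-methoxyphenyl)-4-oxo-4H-chromen-8-yl]benzoyl chloride; 15 (Z)-4-(dimethylamino)-3-(p-tolylsulfinyl)but-3-en-2-one
Product: 17 6-{4-(benzyloxy)-3-[5,7-bis(benzyloxy)-2-(4-methoxyphenyl)-4-oxo-4H-chromen-8-yl]phenyl}-3-(p-tolylsulfinyl)-4H-pyran-4-one, via diketo enaminone 16 (not isolated)
Conditions: 15 (1.5 equiv), LiN(SiMe3)2 (3 equiv) added to the mixture, THF, −78 °C; then CF3CO2H, CH2Cl2, rt
Reagents that add atoms: none
Why: In situ C-acylation of the anion formed at the acetyl methyl of the vinylogous amide gives the 1,3-diketone 16, whose enol oxygen then adds to the enamine carbon under acid and expels dimethylamine (addition–elimination, 6-endo-trig), an established 4-pyranone synthesis from α-aminomethylene ketones that leaves the sulfinyl group at C3.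

Step 13
Reactants: 18 methyl (E)-3-methoxybut-2-enoate
Product: 19 1,3-dimethoxy-1-(trimethylsilyloxy)buta-1,3-diene (ketene acetal geometry as drawn, immaterial)
Conditions: LiN(iPr)2, THF, −78 °C; Me3SiCl; non-aqueous work-up, distil
Reagents that add atoms: chlorotrimethylsilane, C[Si](C)(C)Cl
Why: γ-Deprotonation of the β-methoxy enoate gives the extended dienolate, which is silylated on oxygen to the ketene silyl acetal diene.

Step 14
Reactants: 17 6-{4-(benzyloxy)-3-[5,7-bis(benzyloxy)-2-(4-methoxyphenyl)-4-oxo-4H-chromen-8-yl]phenyl}-3-(p-tolylsulfinyl)-4H-pyran-4-one; 19 1,3-dimethoxy-1-(trimethylsilyloxy)buta-1,3-diene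
Product: 23 5,7-bis(benzyloxy)-8-[2-(benzyloxy)-5-(5-hydroxy-7-methoxy-4-oxo-4H-chromen-2-yl)phenyl]-2-(4-methoxyphenyl)-4H-chromen-4-one, via cis-fused sulfinyl cycloadduct 20 (not isolated), via dihydro mixed ketal 21 (not isolated), via aryl trimethylsilyl ether 22 (not isolated)
Conditions: 19 (3 equiv), toluene, −20 °C to rt, then 70 °C; then 1 M HCl, THF, rt
Reagents that add atoms: none
Why: Proposed new method: the electron-rich ketene-acetal diene 19 should add to the C2=C3 bond of pyranone 17, activated by both the C4 ketone and the sulfinyl group, in an asynchronous, Mukaiyama–Michael-like [4+2] cycloaddition in which the CH2 terminus bonds first to the oxygen-bearing C2 (future C8a) and the acetal carbon then closes the six-membered carbocycle onto C3 (future C4a), so ring A arises by a [4+2] closure that forms C8–C8a and C4a–C5. The closest known reactions are the regiocontrolled benzannulations of halo- and sulfinylquinones with 1,1-dioxygenated siloxydienes and the Diels–Alder reactions of chromones bearing an acceptor at C3 with siloxydienes. Suprafacial addition gives the cis-fused adduct 20 with the sulfinyl group and the C8a hydrogen syn, so thermal syn-elimination of p-toluenesulfenic acid should give 21, 1,4-loss of methanol across C5 and C8 should aromatise it to silyl ether 22, and dilute acid should free the chelated C5 phenol. No stereocentre survives: the two ring-fusion centres set by the cycloaddition are erased by the elimination and the sulfur centre leaves with the sulfenic acid. Regiochemistry is required and is secured by the polarisation of both partners (nucleophilic CH2 terminus to the doubly activated β-carbon), which places the hydroxyl from the acetal carbon at C5 and the methoxy from the enol-ether carbon at C7. Chemoselectivity is secured because the aryl-substituted C5=C6 bond of the pyranone and the C2=C3 bond of flavone 2 lack sulfinyl activation, and neutral aprotic conditions keep the mixed ketal intact until the sulfenic acid has gone.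

Step 15
Reactants: 23 5,7-bis(benzyloxy)-8-[2-(benzyloxy)-5-(5-hydroxy-7-methoxy-4-oxo-4H-chromen-2-yl)phenyl]-2-(4-methoxyphenyl)-4H-chromen-4-one
Product: 24 putraflavone
Conditions: BCl3, pentamethylbenzene, CH2Cl2, −78 to −40 °C; then MeOH/H2O
Reagents that add atoms: none
Why: BCl3 cleaves aryl benzyl ethers at low temperature by O-coordination and loss of a benzyl cation, which pentamethylbenzene traps by Friedel–Crafts alkylation, while the non-chelated methyl ethers at C7 of flavone 1 and on the anisyl ring are not cleaved at this temperature.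

**Compound list**

1 | 2',4',6'-trihydroxyacetophenone | CC(=O)c1c(O)cc(O)cc1O | starting material
2 | 1-[2,4-bis(benzyloxy)-6-hydroxyphenyl]ethanone | CC(=O)c1c(O)cc(OCc2ccccc2)cc1OCc1ccccc1 | intermediate
3 | 4-methoxybenzaldehyde | COc1ccc(C=O)cc1 | starting material
4 | (E)-1-[2,4-bis(benzyloxy)-6-hydroxyphenyl]-3-(4-methoxyphenyl)prop-2-en-1-one | COc1ccc(/C=C/C(=O)c2c(O)cc(OCc3ccccc3)cc2OCc2ccccc2)cc1 | intermediate
5 | 5,7-bis(benzyloxy)-2-(4-methoxyphenyl)-4H-chromen-4-one | COc1ccc(-c2cc(=O)c3c(OCc4ccccc4)cc(OCc4ccccc4)cc3o2)cc1 | intermediate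
6 | 5,7-bis(benzyloxy)-8-iodo-2-(4-methoxyphenyl)-4H-chromen-4-one | COc1ccc(-c2cc(=O)c3c(OCc4ccccc4)cc(OCc4ccccc4)c(I)c3o2)cc1 | intermediate
7 | methyl 4-hydroxy-3-iodobenzoate | COC(=O)c1ccc(O)c(I)c1 | starting material
8 | methyl 4-(benzyloxy)-3-iodobenzoate | COC(=O)c1ccc(OCc2ccccc2)c(I)c1 | intermediate
9 | methyl 4-(benzyloxy)-3-(4,4,5,5-tetramethyl-1,3,2-dioxaborolan-2-yl)benzoate | COC(=O)c1ccc(OCc2ccccc2)c(B2OC(C)(C)C(C)(C)O2)c1 | intermediate
10 | methyl 4-(benzyloxy)-3-[5,7-bis(benzyloxy)-2-(4-methoxyphenyl)-4-oxo-4H-chromen-8-yl]benzoate | COC(=O)c1ccc(OCc2ccccc2)c(-c2c(OCc3ccccc3)cc(OCc3ccccc3)c3c(=O)cc(-c4ccc(OC)cc4)oc23)c1 | intermediate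
11 | 4-(benzyloxy)-3-[5,7-bis(benzyloxy)-2-(4-methoxyphenyl)-4-oxo-4H-chromen-8-yl]benzoic acid | OC(=O)c1ccc(OCc2ccccc2)c(-c2c(OCc3ccccc3)cc(OCc3ccccc3)c3c(=O)cc(-c4ccc(OC)cc4)oc23)c1 | intermediate
12 | 4-(benzyloxy)-3-[5,7-bis(benzyloxy)-2-(4-methoxyphenyl)-4-oxo-4H-chromen-8-yl]benzoyl chloride | O=C(Cl)c1ccc(OCc2ccccc2)c(-c2c(OCc3ccccc3)cc(OCc3ccccc3)c3c(=O)cc(-c4ccc(OC)cc4)oc23)c1 | intermediate
13 | methyl p-tolyl sulfoxide (racemic) | Cc1ccc(S(C)=O)cc1 | starting material
14 | 1-(p-tolylsulfinyl)propan-2-one (racemic) | CC(=O)CS(=O)c1ccc(C)cc1 | intermediate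
15 | (Z)-4-(dimethylamino)-3-(p-tolylsulfinyl)but-3-en-2-one (racemic at sulfur) | CC(=O)/C(=C/N(C)C)S(=O)c1ccc(C)cc1 | intermediate
16 | (Z)-1-{4-(benzyloxy)-3-[5,7-bis(benzyloxy)-2-(4-methoxyphenyl)-4-oxo-4H-chromen-8-yl]phenyl}-5-(dimethylamino)-4-(p-tolylsulfinyl)pent-4-ene-1,3-dione (not isolated) | CN(C)/C=C(/C(=O)CC(=O)c1ccc(OCc2ccccc2)c(-c2c(OCc3ccccc3)cc(OCc3ccccc3)c3c(=O)cc(-c4ccc(OC)cc4)oc23)c1)S(=O)c1ccc(C)cc1 | intermediate
17 | 6-{4-(benzyloxy)-3-[5,7-bis(benzyloxy)-2-(4-methoxyphenyl)-4-oxo-4H-chromen-8-yl]phenyl}-3-(p-tolylsulfinyl)-4H-pyran-4-one (racemic at sulfur) | Cc1ccc(S(=O)c2coc(-c3ccc(OCc4ccccc4)c(-c4c(OCc5ccccc5)cc(OCc5ccccc5)c5c(=O)cc(-c6ccc(OC)cc6)oc45)c3)cc2=O)cc1 | intermediate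
18 | methyl (E)-3-methoxybut-2-enoate | CO/C(C)=C/C(=O)OC | starting material
19 | 1,3-dimethoxy-1-(trimethylsilyloxy)buta-1,3-diene | CO/C(O[Si](C)(C)C)=C\C(OC)=C | intermediate
20 | cis-fused cycloadduct, 2-aryl-5,7-dimethoxy-4a-(p-tolylsulfinyl)-5-(trimethylsilyloxy)-4a,5,8,8a-tetrahydro-4H-chromen-4-one (aryl as in 17; relative configuration at the ring fusion shown, racemic; ketal carbon and sulfur as mixtures; not isolated) | COC1=CC(OC)(O[Si](C)(C)C)[C@@]2(S(=O)c3ccc(C)cc3)C(=O)C=C(c3ccc(OCc4ccccc4)c(-c4c(OCc5ccccc5)cc(OCc5ccccc5)c5c(=O)cc(-c6ccc(OC)cc6)oc45)c3)O[C@H]2C1 | intermediate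
21 | 2-aryl-5,7-dimethoxy-5-(trimethylsilyloxy)-5,8-dihydro-4H-chromen-4-one (aryl as in 17; racemic; not isolated) | COC1=CC(OC)(O[Si](C)(C)C)C2=C(C1)OC(c1ccc(OCc3ccccc3)c(-c3c(OCc4ccccc4)cc(OCc4ccccc4)c4c(=O)cc(-c5ccc(OC)cc5)oc34)c1)=CC2=O | intermediate
22 | 5,7-bis(benzyloxy)-8-{2-(benzyloxy)-5-[7-methoxy-4-oxo-5-(trimethylsilyloxy)-4H-chromen-2-yl]phenyl}-2-(4-methoxyphenyl)-4H-chromen-4-one (not isolated) | COc1cc(O[Si](C)(C)C)c2c(=O)cc(-c3ccc(OCc4ccccc4)c(-c4c(OCc5ccccc5)cc(OCc5ccccc5)c5c(=O)cc(-c6ccc(OC)cc6)oc45)c3)oc2c1 | intermediate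
23 | 5,7-bis(benzyloxy)-8-[2-(benzyloxy)-5-(5-hydroxy-7-methoxy-4-oxo-4H-chromen-2-yl)phenyl]-2-(4-methoxyphenyl)-4H-chromen-4-one | COc1cc(O)c2c(=O)cc(-c3ccc(OCc4ccccc4)c(-c4c(OCc5ccccc5)cc(OCc5ccccc5)c5c(=O)cc(-c6ccc(OC)cc6)oc45)c3)oc2c1 | intermediate
24 | putraflavone, 5,7-dihydroxy-8-[2-hydroxy-5-(5-hydroxy-7-methoxy-4-oxo-4H-chromen-2-yl)phenyl]-2-(4-methoxyphenyl)-4H-chromen-4-one | COc1ccc(-c2cc(=O)c3c(O)cc(O)c(-c4cc(-c5cc(=O)c6c(O)cc(OC)cc6o5)ccc4O)c3o2)cc1 | target

**Summary**

Total step count: 15.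
Longest linear sequence: 10 steps (steps 1, 2, 3, 4, 7, 8, 9, 12, 14, 15).

**Steps most likely to fail**

1. Step 14 (Proposed new method). The diene may add only in the conjugate sense without ring closure, or be consumed by the liberated sulfenic acid. The mixed ketal may also collapse before the sulfenic acid is lost, which opens the pyranone by β-elimination of the ring oxygen. Fallback by known chemistry, setting out from acid chloride 12: commercial 2',6'-dihydroxy-4'-methoxyacetophenone is treated with LiN(SiMe3)2 (4 equiv) in THF at −78 °C and C-acylated with 12 to give 1-{4-(benzyloxy)-3-[5,7-bis(benzyloxy)-2-(4-methoxyphenyl)-4-oxo-4H-chromen-8-yl]phenyl}-3-(2,6-dihydroxy-4-methoxyphenyl)propane-1,3-dione F1. Cyclodehydration of this diketone with catalytic p-toluenesulfonic acid in toluene at 80 °C involves either of the two equivalent phenols and returns to the route at 23.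

2. Step 12. The amide base may attack the acid chloride, the enaminone anion may be acylated on oxygen, or the sulfinyl oxygen may be acylated and the sulfoxide degraded before C-acylation. Fallback, setting out from 12, carries sulfur at the sulfide level and oxidises last:
   - 4-Methylbenzenethiol is alkylated with chloroacetone (K2CO3, acetone) to 1-(p-tolylsulfanyl)propan-2-one F2.
   - Condensation with N,N-dimethylformamide dimethyl acetal gives (Z)-4-(dimethylamino)-3-(p-tolylsulfanyl)but-3-en-2-one F3.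
   - Its anion (LiN(SiMe3)2, THF, −78 °C) is acylated by 12 to the sulfide diketo enaminone F4, which is closed with CF3CO2H to 6-{4-(benzyloxy)-3-[5,7-bis(benzyloxy)-2-(4-methoxyphenyl)-4-oxo-4H-chromen-8-yl]phenyl}-3-(p-tolylsulfanyl)-4H-pyran-4-one F5.
   - One equivalent of mCPBA in CH2Cl2 at −40 °C oxidises the vinyl sulfide to the sulfoxide and returns to the route at 17.

3. Step 7. Protodeboronation of the ortho-alkoxy boronate and slow transmetalation at the tri-ortho-substituted axis may stall the coupling. Fallback, setting out from iodide 8 and iodoflavone 6, replaces boron by zinc: insertion of zinc dust into 8 (LiCl, THF, 45 °C) gives [2-(benzyloxy)-5-(methoxycarbonyl)phenyl]zinc iodide F6, and Negishi coupling with 6 (Pd(OAc)2, SPhos, THF, 60 °C) returns to the route at 10.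

**Further compounds**

F1 | step 14 | 1-{4-(benzyloxy)-3-[5,7-bis(benzyloxy)-2-(4-methoxyphenyl)-4-oxo-4H-chromen-8-yl]phenyl}-3-(2,6-dihydroxy-4-methoxyphenyl)propane-1,3-dione | COc1cc(O)c(C(=O)CC(=O)c2ccc(OCc3ccccc3)c(-c3c(OCc4ccccc4)cc(OCc4ccccc4)c4c(=O)cc(-c5ccc(OC)cc5)oc34)c2)c(O)c1
F2 | step 12 | 1-(p-tolylsulfanyl)propan-2-one | CC(=O)CSc1ccc(C)cc1
F3 | step 12 | (Z)-4-(dimethylamino)-3-(p-tolylsulfanyl)but-3-en-2-one | CC(=O)/C(=C/N(C)C)Sc1ccc(C)cc1
F4 | step 12 | (Z)-1-{4-(benzyloxy)-3-[5,7-bis(benzyloxy)-2-(4-methoxyphenyl)-4-oxo-4H-chromen-8-yl]phenyl}-5-(dimethylamino)-4-(p-tolylsulfanyl)pent-4-ene-1,3-dione | CN(C)/C=C(/C(=O)CC(=O)c1ccc(OCc2ccccc2)c(-c2c(OCc3ccccc3)cc(OCc3ccccc3)c3c(=O)cc(-c4ccc(OC)cc4)oc23)c1)Sc1ccc(C)cc1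
F5 | step 12 | 6-{4-(benzyloxy)-3-[5,7-bis(benzyloxy)-2-(4-methoxyphenyl)-4-oxo-4H-chromen-8-yl]phenyl}-3-(p-tolylsulfanyl)-4H-pyran-4-one | Cc1ccc(Sc2coc(-c3ccc(OCc4ccccc4)c(-c4c(OCc5ccccc5)cc(OCc5ccccc5)c5c(=O)cc(-c6ccc(OC)cc6)oc45)c3)cc2=O)cc1
F6 | step 7 | [2-(benzyloxy)-5-(methoxycarbonyl)phenyl]zinc iodide | COC(=O)c1ccc(OCc2ccccc2)c([Zn]I)c1
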